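The furofuran (furo[3,4-c]furan numbering; guaiacyl on C1, benzofuranyl on C4) is cut at the ring-fusion bond C3a–C6a and at the ether bond C6–O5, so both tetrahydrofuran rings come from one open-chain ester. The precursor is the 3-oxopropanoate of a Sharpless-derived trans aryl glycidol that already carries the cis-dihydrobenzofuran arm. Base makes its enolate open the oxirane at the non-benzylic carbon, and the benzylic alkoxide set free closes onto the formyl carbon. The step exploits the 1,3-relation of O5 and C6a across C4–C3a and the cis H-4/H-3a (endo aryl) pattern, the signature of anti opening of a trans epoxide. Hydrogenation, aryllithium addition and exo-face silane reduction then set C6a and the endo aryl at C1.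

Key step: step 12

Remark on the structure: as drawn, the target has both aryl groups endo on the furofuran (H-1/H-6a and H-4/H-3a cis, all four centers S) and a 2,3-cis dihydrobenzofuran (2S,3S); the route is built for exactly this isomer.

Assumption: the sense of induction in step 6 is taken by analogy with reported PTTL-catalysed insertions (the R ligand giving the 2S ether carbon); if it proves opposite, the S-configured catalyst is used and nothing else changes.

Abbreviation in names: DBF = (2S,3S)-3-{[tert-butyl(dimethyl)silyl]oxymethyl}-7-methoxy-2-[3-methoxy-4-(triisopropylsilyloxy)phenyl]-2,3-dihydro-1-benzofuran-5-yl (2,3-cis). Ring 1 of the core holds O2, ring 2 holds O5.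

Step 1
Reactants: 1 4-bromo-2-methoxyphenol
Product: 2 4-bromo-2-iodo-6-methoxyphenol
Conditions: NIS, TsOH (cat.), MeCN, 0 °C to rt
Reagents that add atoms: N-iodosuccinimide, O=C1CCC(=O)N1I
Why: Electrophilic iodination of the phenol goes to the only free position ortho to the hydroxyl group, the para position being blocked by bromine.

Step 2
Reactants: 3 vanillin
Product: 4 3-methoxy-4-(triisopropylsilyloxy)benzaldehyde
Conditions: TIPSCl, imidazole, DMF, rt
Reagents that add atoms: triisopropylsilyl chloride, CC(C)[Si](Cl)(C(C)C)C(C)C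
Why: Standard silylation of a phenol; the bulky silyl ether is chosen to survive the later base, hydride and aryllithium steps and to leave with fluoride at the end.

Step 3
Reactants: 4 3-methoxy-4-(triisopropylsilyloxy)benzaldehyde
Product: 5 [3-methoxy-4-(triisopropylsilyloxy)phenyl]methanol
Conditions: NaBH4, MeOH, 0 °C
Reagents that add atoms: none
Why: Borohydride reduction of the aldehyde to the benzylic alcohol leaves the aryl silyl ether untouched.

Step 4
Reactants: 2 4-bromo-2-iodo-6-methoxyphenol; 5 [3-methoxy-4-(triisopropylsilyloxy)phenyl]methanol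
Product: 6 5-bromo-1-iodo-3-methoxy-2-{[3-methoxy-4-(triisopropylsilyloxy)benzyl]oxy}benzene
Conditions: PPh3, DIAD, THF, 0 °C to rt
Reagents that add atoms: none
Why: Mitsunobu etherification joins the acidic phenol to the primary benzylic alcohol under neutral conditions that spare the silyl ether and both halogens.

Step 5
Reactants: 6 5-bromo-1-iodo-3-methoxy-2-{[3-methoxy-4-(triisopropylsilyloxy)benzyl]oxy}benzene
Product: 7 methyl 2-(5-bromo-3-methoxy-2-{[3-methoxy-4-(triisopropylsilyloxy)benzyl]oxy}phenyl)-2-diazoacetate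
Conditions: methyl diazoacetate, Pd(PPh3)4 (5 mol%), Ag2CO3 (0.5 equiv), Et3N, toluene, rt
Reagents that add atoms: methyl diazoacetate, COC(=O)C=[N+]=[N-]
Why: Palladium-catalysed cross-coupling of an aryl iodide with a diazoacetate keeps the diazo group and, at room temperature, takes place at the C–I bond only, leaving the C–Br bond.

Step 6
Reactants: 7 methyl 2-(5-bromo-3-methoxy-2-{[3-methoxy-4-(triisopropylsilyloxy)benzyl]oxy}phenyl)-2-diazoacetate
Product: 8 methyl (2S,3R)-5-bromo-7-methoxy-2-[3-methoxy-4-(triisopropylsilyloxy)phenyl]-2,3-dihydro-1-benzofuran-3-carboxylate (2,3-cis)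
Conditions: Rh2(R-PTTL)4 (1 mol%; PTTL = N-phthaloyl-tert-leucinate), toluene, −60 °C
Reagents that add atoms: none
Why: Intramolecular 1,5-C–H insertion of the rhodium carbenoid into the benzylic ether C–H bond closes the dihydrofuran ring, the concerted insertion giving the kinetic 2,3-cis ester and the chiral carboxylate ligands fixing both new stereocenters (C-2 S, C-3 R).

Step 7
Reactants: 8 methyl (2S,3R)-5-bromo-7-methoxy-2-[3-methoxy-4-(triisopropylsilyloxy)phenyl]-2,3-dihydro-1-benzofuran-3-carboxylate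
Product: 9 {(2S,3S)-5-bromo-7-methoxy-2-[3-methoxy-4-(triisopropylsilyloxy)phenyl]-2,3-dihydro-1-benzofuran-3-yl}methanol (2,3-cis)
Conditions: iBu2AlH (3 equiv), CH2Cl2, −78 to −30 °C
Reagents that add atoms: none
Why: Non-basic hydride reduction of the ester to the primary alcohol removes the acidic C-3 hydrogen before the cis ester can epimerise to trans (the change of descriptor at C-3 is only a change of priorities).

Step 8
Reactants: 9 {(2S,3S)-5-bromo-7-methoxy-2-[3-methoxy-4-(triisopropylsilyloxy)phenyl]-2,3-dihydro-1-benzofuran-3-yl}methanol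
Product: 10 tert-butyl({(2S,3S)-5-bromo-7-methoxy-2-[3-methoxy-4-(triisopropylsilyloxy)phenyl]-2,3-dihydro-1-benzofuran-3-yl}methoxy)dimethylsilane
Conditions: TBSCl, imidazole, DMF, rt
Reagents that add atoms: tert-butyldimethylsilyl chloride, CC(C)(C)[Si](C)(C)Cl
Why: Standard silylation of the primary alcohol, needed so that only one hydroxyl group is acylated in step 10.

Step 9
Reactants: 10 tert-butyl({(2S,3S)-5-bromo-7-methoxy-2-[3-methoxy-4-(triisopropylsilyloxy)phenyl]-2,3-dihydro-1-benzofuran-3-yl}methoxy)dimethylsilane; 11 (E)-3-(tributylstannyl)prop-2-en-1-ol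
Product: 12 (E)-3-DBF-prop-2-en-1-ol
Conditions: Pd(PPh3)4 (5 mol%), toluene, 100 °C
Reagents that add atoms: none
Why: Stille coupling of the aryl bromide with the (E)-alkenylstannane transfers the hydroxypropenyl group with retention of the alkene geometry under neutral, fluoride-free conditions.

Step 10
Reactants: 12 (E)-3-DBF-prop-2-en-1-ol
Product: 14 [(2R,3R)-3-DBF-oxiran-2-yl]methyl acetate, via epoxy alcohol 13 (not isolated)
Conditions: Ti(OiPr)4 (10 mol%), D-(−)-diisopropyl tartrate (12 mol%), t-BuOOH, 4 Å MS, CH2Cl2, −20 °C; then P(OMe)3; then Ac2O, Et3N, DMAP (cat.), −20 °C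
Reagents that add atoms: tert-butyl hydroperoxide, CC(C)(C)OO; acetic anhydride, CC(=O)OC(C)=O
Why: Sharpless asymmetric epoxidation of the (E)-allylic alcohol with the D-tartrate ligand gives the (2R,3R)-trans epoxide, which holds the later C-4 and (before inversion) C-3a, and acetylation in the same flask avoids isolating the acid-labile electron-rich epoxy alcohol.

Step 11
Reactants: 14 [(2R,3R)-3-DBF-oxiran-2-yl]methyl acetate
Product: 15 [(2R,3R)-3-DBF-oxiran-2-yl]methyl 3-oxopropanoate (mainly as its hydrogen-bonded enol)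
Conditions: LiN(iPr)2 (2.1 equiv), THF, −78 °C; CF3CH2OCHO; AcOH, −78 °C, pH 7 buffer
Reagents that add atoms: 2,2,2-trifluoroethyl formate, O=COCC(F)(F)F
Why: Crossed Claisen formylation of the preformed lithium ester enolate with the activated formate gives the β-oxo ester, which rests as its chelated lithium enolate at −78 °C, where neither enolate attacks the oxirane.

Step 12
Reactants: 15 [(2R,3R)-3-DBF-oxiran-2-yl]methyl 3-oxopropanoate
Product: 18 (3aS,4S)-4-DBF-3a,4-dihydro-1H,3H-furo[3,4-c]furan-1-one, via hydroxy formyl lactone 16 (not isolated), via bicyclic lactol 17 (not isolated)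
Conditions: KOt-Bu (1.0 equiv), 18-crown-6, THF, 0 to 50 °C; AcOH; then PPTS, 4 Å MS, CH2Cl2, rt
Reagents that add atoms: none
Why: Proposed new method: KOt-Bu turns the β-oxo ester into its potassium enolate, whose α-carbon attacks the non-benzylic oxirane carbon from the side opposite the C–O bond and so closes ring 1 (the γ-lactone, bond C3a–C6a) in a 5-exo-tet alkylation that runs through the formyl enolate (enolexo) with inversion at C-3a; the benzylic alkoxide set free then adds to the formyl carbon and closes ring 2 (bond C6–O5) in a 5-exo-trig hemiacetalisation, and the acid step removes water to give the enol ether. The closest known reaction types are the alkylation of 1,3-dicarbonyl anions by epoxides with ring closure onto a carbonyl group (the classical route to α-acyl lactones and dihydrofurans) and the base-mediated 5-exo closure of glycidyl carbamates at C-2; what has not been shown is the union of both in an ester-tethered glycidyl 3-oxopropanoate. C-4 is carried over unchanged from the Sharpless epoxide, C-3a is fixed by the stereospecific anti opening of the trans oxirane, which puts H-3a cis to H-4 and the aryl group endo, and C-6a ends sp2 and is set in step 13. The step needs attack at the non-benzylic carbon (5-exo) and not at the benzylic one (6-endo), which the short planar ester tether and the strictly basic, aprotic medium (no help for ionisation of the benzylic C–O bond) should secure. It also needs the alkoxide to close on the aldehyde and not on the lactone carbonyl (translactonisation), which is secured because proton transfer from the far more acidic formyl lactone leaves the lactone as an unreactive enolate until the neutral work-up, where lactol formation is the fast process.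

Step 13
Reactants: 18 (3aS,4S)-4-DBF-3a,4-dihydro-1H,3H-furo[3,4-c]furan-1-one
Product: 19 (3aS,4S,6aS)-4-DBF-tetrahydro-1H,3H-furo[3,4-c]furan-1-one (cis-fused; aryl endo)
Conditions: H2 (1 atm), Pd/C, pyridine (0.5 equiv), EtOAc, rt
Reagents that add atoms: none
Why: Hydrogen is delivered to the enol-ether double bond from the face of H-3a, the only one that gives the strain-free cis-fused bicycle and the one not shielded by the endo aryl group, which sets C-6a, while pyridine tempers the catalyst against benzylic C–O cleavage.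

Step 14
Reactants: 1 4-bromo-2-methoxyphenol
Product: 20 (4-bromo-2-methoxyphenoxy)triisopropylsilane
Conditions: TIPSCl, imidazole, DMF, rt
Reagents that add atoms: triisopropylsilyl chloride, CC(C)[Si](Cl)(C(C)C)C(C)C
Why: Standard silylation of the phenol gives an aryl bromide fit for bromine–lithium exchange.

Step 15
Reactants: 19 (3aS,4S,6aS)-4-DBF-tetrahydro-1H,3H-furo[3,4-c]furan-1-one; 20 (4-bromo-2-methoxyphenoxy)triisopropylsilane
Product: 22 (3aS,4S,6aS)-4-DBF-1-[3-methoxy-4-(triisopropylsilyloxy)phenyl]tetrahydro-1H,3H-furo[3,4-c]furan-1-ol (hemiketal; both C-1 epimers), via aryllithium 21 (not isolated)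
Conditions: 20, n-BuLi, THF, −78 °C; then 19, −78 °C; aq. NH4Cl
Reagents that add atoms: none
Why: Bromine–lithium exchange gives the aryllithium, which adds once to the γ-lactone because the lithium hemiketal alkoxide does not collapse to the ketone at −78 °C, as in the synthesis of C-aryl glycosides from lactones (C-1 is not yet fixed).

Step 16
Reactants: 22 (3aS,4S,6aS)-4-DBF-1-[3-methoxy-4-(triisopropylsilyloxy)phenyl]tetrahydro-1H,3H-furo[3,4-c]furan-1-ol
Product: 23 (1S,3aS,4S,6aS)-4-DBF-1-[3-methoxy-4-(triisopropylsilyloxy)phenyl]tetrahydro-1H,3H-furo[3,4-c]furan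
Conditions: Et3SiH, BF3·OEt2, CH2Cl2, −78 °C; Et3N quench
Reagents that add atoms: none
Why: Ionic reduction of the lactol, in which BF3 forms the aryl-stabilised bicyclic oxocarbenium ion and the silane hydride attacks its convex face, cis to H-6a, so that the aryl group at C-1 ends endo (1S).

Step 17
Reactants: 23 (1S,3aS,4S,6aS)-4-DBF-1-[3-methoxy-4-(triisopropylsilyloxy)phenyl]tetrahydro-1H,3H-furo[3,4-c]furan
Product: 24 4-[(1S,3aS,4S,6aS)-4-[(2S,3S)-3-(hydroxymethyl)-2-(4-hydroxy-3-methoxyphenyl)-7-methoxy-2,3-dihydro-1-benzofuran-5-yl]tetrahydro-1H,3H-furo[3,4-c]furan-1-yl]-2-methoxyphenol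
Conditions: Bu4NF, AcOH, THF, 0 °C to rt
Reagents that add atoms: none
Why: Fluoride cleaves the three silyl ethers, and acetic acid buffers the phenoxides so that the base-sensitive para-hydroxybenzylic ethers do not open.

Compound list

1 | 4-bromo-2-methoxyphenol | COc1cc(Br)ccc1O | starting material
2 | 4-bromo-2-iodo-6-methoxyphenol | COc1cc(Br)cc(I)c1O | intermediate
3 | vanillin (4-hydroxy-3-methoxybenzaldehyde) | COc1cc(C=O)ccc1O | starting material
4 | 3-methoxy-4-(triisopropylsilyloxy)benzaldehyde | COc1cc(C=O)ccc1O[Si](C(C)C)(C(C)C)C(C)C | intermediate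
5 | [3-methoxy-4-(triisopropylsilyloxy)phenyl]methanol | COc1cc(CO)ccc1O[Si](C(C)C)(C(C)C)C(C)C | intermediate
6 | 5-bromo-1-iodo-3-methoxy-2-{[3-methoxy-4-(triisopropylsilyloxy)benzyl]oxy}benzene | COc1cc(Br)cc(I)c1OCc1ccc(O[Si](C(C)C)(C(C)C)C(C)C)c(OC)c1 | intermediate
7 | methyl 2-(5-bromo-3-methoxy-2-{[3-methoxy-4-(triisopropylsilyloxy)benzyl]oxy}phenyl)-2-diazoacetate | COC(=O)C(=[N+]=[N-])c1cc(Br)cc(OC)c1OCc1ccc(O[Si](C(C)C)(C(C)C)C(C)C)c(OC)c1 | intermediate
8 | methyl (2S,3R)-5-bromo-7-methoxy-2-[3-methoxy-4-(triisopropylsilyloxy)phenyl]-2,3-dihydro-1-benzofuran-3-carboxylate (2,3-cis) | Brc1cc(OC)c2c(c1)[C@@H](C(=O)OC)[C@@H](c1ccc(O[Si](C(C)C)(C(C)C)C(C)C)c(OC)c1)O2 | intermediate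
9 | {(2S,3S)-5-bromo-7-methoxy-2-[3-methoxy-4-(triisopropylsilyloxy)phenyl]-2,3-dihydro-1-benzofuran-3-yl}methanol (2,3-cis) | Brc1cc(OC)c2c(c1)[C@@H](CO)[C@@H](c1ccc(O[Si](C(C)C)(C(C)C)C(C)C)c(OC)c1)O2 | intermediate
10 | tert-butyl({(2S,3S)-5-bromo-7-methoxy-2-[3-methoxy-4-(triisopropylsilyloxy)phenyl]-2,3-dihydro-1-benzofuran-3-yl}methoxy)dimethylsilane | Brc1cc(OC)c2c(c1)[C@@H](CO[Si](C)(C)C(C)(C)C)[C@@H](c1ccc(O[Si](C(C)C)(C(C)C)C(C)C)c(OC)c1)O2 | intermediate
11 | (E)-3-(tributylstannyl)prop-2-en-1-ol | CCCC[Sn](CCCC)(CCCC)/C=C/CO | starting material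
12 | (E)-3-DBF-prop-2-en-1-ol | OC/C=C/c1cc(OC)c2c(c1)[C@@H](CO[Si](C)(C)C(C)(C)C)[C@@H](c1ccc(O[Si](C(C)C)(C(C)C)C(C)C)c(OC)c1)O2 | intermediate
13 | [(2R,3R)-3-DBF-oxiran-2-yl]methanol (trans epoxide) | OC[C@H]1O[C@@H]1c3cc(OC)c4c(c3)[C@@H](CO[Si](C)(C)C(C)(C)C)[C@@H](c3ccc(O[Si](C(C)C)(C(C)C)C(C)C)c(OC)c3)O4 | intermediate
14 | [(2R,3R)-3-DBF-oxiran-2-yl]methyl acetate | CC(=O)OC[C@H]1O[C@@H]1c3cc(OC)c4c(c3)[C@@H](CO[Si](C)(C)C(C)(C)C)[C@@H](c3ccc(O[Si](C(C)C)(C(C)C)C(C)C)c(OC)c3)O4 | intermediate
15 | [(2R,3R)-3-DBF-oxiran-2-yl]methyl 3-oxopropanoate (drawn as the aldehyde tautomer) | O=CCC(=O)OC[C@H]1O[C@@H]1c3cc(OC)c4c(c3)[C@@H](CO[Si](C)(C)C(C)(C)C)[C@@H](c3ccc(O[Si](C(C)C)(C(C)C)C(C)C)c(OC)c3)O4 | intermediate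
16 | (4S)-4-[(S)-hydroxy(DBF)methyl]-2-oxotetrahydrofuran-3-carbaldehyde (present as its potassium enolate; C-3 not defined) | O=CC1C(=O)OC[C@H]1[C@H](O)c3cc(OC)c4c(c3)[C@@H](CO[Si](C)(C)C(C)(C)C)[C@@H](c3ccc(O[Si](C(C)C)(C(C)C)C(C)C)c(OC)c3)O4 | intermediate
17 | (3aS,4S,6aS)-4-DBF-6-hydroxytetrahydro-1H,3H-furo[3,4-c]furan-1-one (lactol; either C-6 epimer) | O=C1OC[C@@H]2[C@H]1C(O)O[C@@H]2c3cc(OC)c4c(c3)[C@@H](CO[Si](C)(C)C(C)(C)C)[C@@H](c3ccc(O[Si](C(C)C)(C(C)C)C(C)C)c(OC)c3)O4 | intermediate
18 | (3aS,4S)-4-DBF-3a,4-dihydro-1H,3H-furo[3,4-c]furan-1-one | O=C1OC[C@@H]2C1=CO[C@@H]2c3cc(OC)c4c(c3)[C@@H](CO[Si](C)(C)C(C)(C)C)[C@@H](c3ccc(O[Si](C(C)C)(C(C)C)C(C)C)c(OC)c3)O4 | intermediate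
19 | (3aS,4S,6aS)-4-DBF-tetrahydro-1H,3H-furo[3,4-c]furan-1-one (cis-fused; aryl endo) | O=C1OC[C@@H]2[C@H]1CO[C@@H]2c3cc(OC)c4c(c3)[C@@H](CO[Si](C)(C)C(C)(C)C)[C@@H](c3ccc(O[Si](C(C)C)(C(C)C)C(C)C)c(OC)c3)O4 | intermediate
20 | (4-bromo-2-methoxyphenoxy)triisopropylsilane | COc1cc(Br)ccc1O[Si](C(C)C)(C(C)C)C(C)C | intermediate
21 | [3-methoxy-4-(triisopropylsilyloxy)phenyl]lithium | [Li]c1ccc(O[Si](C(C)C)(C(C)C)C(C)C)c(OC)c1 | intermediate
22 | (3aS,4S,6aS)-4-DBF-1-[3-methoxy-4-(triisopropylsilyloxy)phenyl]tetrahydro-1H,3H-furo[3,4-c]furan-1-ol (hemiketal; both C-1 epimers) | COc1cc(C2(O)OC[C@@H]3[C@H]2CO[C@@H]3c4cc(OC)c5c(c4)[C@@H](CO[Si](C)(C)C(C)(C)C)[C@@H](c4ccc(O[Si](C(C)C)(C(C)C)C(C)C)c(OC)c4)O5)ccc1O[Si](C(C)C)(C(C)C)C(C)C | intermediate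
23 | (1S,3aS,4S,6aS)-4-DBF-1-[3-methoxy-4-(triisopropylsilyloxy)phenyl]tetrahydro-1H,3H-furo[3,4-c]furan (both aryl groups endo) | COc1cc([C@H]2OC[C@@H]3[C@H]2CO[C@@H]3c4cc(OC)c5c(c4)[C@@H](CO[Si](C)(C)C(C)(C)C)[C@@H](c4ccc(O[Si](C(C)C)(C(C)C)C(C)C)c(OC)c4)O5)ccc1O[Si](C(C)C)(C(C)C)C(C)C | intermediate
24 | 4-[(1S,3aS,4S,6aS)-4-[(2S,3S)-3-(hydroxymethyl)-2-(4-hydroxy-3-methoxyphenyl)-7-methoxy-2,3-dihydro-1-benzofuran-5-yl]tetrahydro-1H,3H-furo[3,4-c]furan-1-yl]-2-methoxyphenol | COc1cc([C@H]2OC[C@@H]3[C@H]2CO[C@@H]3c2cc(OC)c3c(c2)[C@@H](CO)[C@@H](c2ccc(O)c(OC)c2)O3)ccc1O | target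

Total step count: 17. Longest linear sequence: 15 steps (3 → 4 → 5 → 6 → 7 → 8 → 9 → 10 → 12 → 14 → 15 → 18 → 19 → 22 → 23 → 24).

Steps most likely to fail

Step 12. The enolate may attack the benzylic oxirane carbon in a 6-endo mode, or the alkylation through the ester tether may be so slow that the epoxide decomposes first. The fallback sets out from 13 (taken from step 10 run without the acetylation and filtered through base-washed silica) and from 4, and comes back at 23. Knoevenagel condensation of 4 with diallyl malonate (piperidine, AcOH, toluene, reflux, water removed) gives diallyl 2-[3-methoxy-4-(triisopropylsilyloxy)benzylidene]malonate F1. With KN(SiMe3)2 (1 equiv) in THF from −40 °C to rt, the alkoxide of 13 adds to F1, the malonate carbanion opens the oxirane at C-2 in a 5-exo closure on a flexible ether tether, and the benzylic alkoxide lactonises onto the cis ester. This gives the bicyclic lactone allyl ester F2; both bonds of the key disconnection still form in one operation, here by textbook malonate–epoxide alkylation and lactonisation. Pd(PPh3)4 with morpholine removes the allyl group and the acid loses CO2 in toluene at 80 °C to give the cis-fused lactone F3. iBu2AlH at −78 °C gives the lactol F4, and Et3SiH with BF3·OEt2 at −78 °C gives 23. The guaiacyl group comes in with the malonate, so steps 11 to 16 fall away. The price is that C-1 is set in the ring closure: the 2,4-cis tetrahydrofuran (both large groups pseudo-equatorial) is expected after equilibration of the conjugate adducts, and a C-1 epimer would have to be separated.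

Step 16. BF3 may ionise the endo benzylic ethers or the cis-dihydrobenzofuran, with epimerisation towards the exo (or trans) series. The fallback sets out from 22 and comes back at 23. MsCl and Et3N in CH2Cl2 at −20 °C dehydrate the hemiketal to the cyclic enol ether F5 (double bond C1=C6a). Hydrogenation (H2, Pd/C, pyridine, EtOAc) then adds both hydrogens from the convex face, cis to H-3a, which gives the same endo aryl group without any Lewis acid.

Step 10. The electron-rich aryl oxirane may be opened by isopropanol or tartrate on titanium, and enantiomeric purity may erode. The fallback sets out from 12 and comes back at 14. Ac2O in pyridine gives the cinnamyl acetate F6. Shi epoxidation with the D-fructose-derived ketone (KHSO5, K2CO3, MeCN–dimethoxymethane–buffer, pH 10.5, 0 °C) gives the (2R,3R)-epoxy acetate 14 in a basic medium free of Lewis acid.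

Further compounds

F1 | step 12 | diallyl 2-[3-methoxy-4-(triisopropylsilyloxy)benzylidene]malonate | C=CCOC(=O)C(=Cc1ccc(O[Si](C(C)C)(C(C)C)C(C)C)c(OC)c1)C(=O)OCC=C
F2 | step 12 | allyl ester of the 6-oxo analogue of 23 with the ester group on C-6a (convex face); lactone in ring 2, both aryl groups endo | COc1cc([C@H]2OC[C@@H]3[C@@]2(C(=O)OCC=C)C(=O)O[C@@H]3c4cc(OC)c5c(c4)[C@@H](CO[Si](C)(C)C(C)(C)C)[C@@H](c4ccc(O[Si](C(C)C)(C(C)C)C(C)C)c(OC)c4)O5)ccc1O[Si](C(C)C)(C(C)C)C(C)C
F3 | step 12 | 6-oxo analogue of 23 (cis-fused γ-lactone in ring 2) | COc1cc([C@H]2OC[C@@H]3[C@H]2C(=O)O[C@@H]3c4cc(OC)c5c(c4)[C@@H](CO[Si](C)(C)C(C)(C)C)[C@@H](c4ccc(O[Si](C(C)C)(C(C)C)C(C)C)c(OC)c4)O5)ccc1O[Si](C(C)C)(C(C)C)C(C)C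
F4 | step 12 | 6-hydroxy analogue of 23 (lactol; either C-6 epimer) | COc1cc([C@H]2OC[C@@H]3[C@H]2C(O)O[C@@H]3c4cc(OC)c5c(c4)[C@@H](CO[Si](C)(C)C(C)(C)C)[C@@H](c4ccc(O[Si](C(C)C)(C(C)C)C(C)C)c(OC)c4)O5)ccc1O[Si](C(C)C)(C(C)C)C(C)C
F5 | step 16 | 1,6a-didehydro analogue of 23 (cyclic enol ether; 3aS,4S) | COc1cc(C2=C3CO[C@H](c4cc(OC)c5c(c4)[C@@H](CO[Si](C)(C)C(C)(C)C)[C@@H](c4ccc(O[Si](C(C)C)(C(C)C)C(C)C)c(OC)c4)O5)[C@@H]3CO2)ccc1O[Si](C(C)C)(C(C)C)C(C)C
F6 | step 10 | (E)-3-DBF-prop-2-en-1-yl acetate | CC(=O)OC/C=C/c1cc(OC)c2c(c1)[C@@H](CO[Si](C)(C)C(C)(C)C)[C@@H](c1ccc(O[Si](C(C)C)(C(C)C)C(C)C)c(OC)c1)O2
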